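The route rests on cutting the bond between the bridging CH2 and C1 of the phenol ring, the carbon flanked by OMe and CH2OMe. The bridge carbon sits on C5 of the isocoumarin benzo ring, ortho to the C6 hydroxyl and para to the C8 methoxy group, so it is carried as a salicylaldehyde-type formyl group. In the key step a regiodefined aryllithium adds to this aldehyde and the carbinol, which ionises to an O-protonated o-quinone methide, is reduced in the same pot by Et3SiH/TFA: C–C bond formation and deoxygenation in one operation. The precursors are 5-formyl-6-hydroxy-8-methoxy-3-methylisocoumarin and a silyl-protected 2-bromo-3-methoxybenzyl methyl ether; desilylation ends the route.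

Key step: step 7

Remark: the target has no stereocentre and is achiral, so there is no enantiomer to select; the only stereocentre on the route (in 15) is formed racemic and is removed in the same step.

Step 1
Reactants: 1 methyl 2,4-dihydroxy-6-methylbenzoate (methyl orsellinate)
Product: 3 methyl 2-methoxy-4-[(4-methoxyphenyl)methoxy]-6-methylbenzoate, via 4-O-PMB salicylate 2 (not isolated)
Conditions: PMBCl (1.05 equiv), K2CO3 (1.2 equiv), DMF, rt; then MeI (3 equiv), K2CO3 (2 equiv), 50 °C
Reagents that add atoms: 4-methoxybenzyl chloride COc1ccc(CCl)cc1; iodomethane CI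
Why: Williamson etherification, in which the 2-OH is locked in a hydrogen bond to the ester carbonyl so that one equivalent of PMBCl should alkylate only the 4-OH, after which the chelated 2-OH is methylated under more forcing conditions in the same pot.

Step 2
Reactants: 3 methyl 2-methoxy-4-[(4-methoxyphenyl)methoxy]-6-methylbenzoate
Product: 6 6-hydroxy-8-methoxy-3-methyl-1H-isochromen-1-one, via PMB keto ester 4 (not isolated), via phenolic keto ester 5 (not isolated)
Conditions: LDA (2.2 equiv), THF, −78 °C; MeC(O)N(OMe)Me (1.5 equiv), −78 → −20 °C; aq NH4Cl; crude: TFA, C6HMe5 (3 equiv), CH2Cl2, 0 °C → rt; then TsOH·H2O (0.2 equiv), PhMe, 100 °C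
Reagents that add atoms: N-methoxy-N-methylacetamide CC(=O)N(C)OC
Why: Lateral (benzylic) lithiation of the o-toluate and Weinreb-amide acylation should give the 2-oxopropyl benzoate, and acid then removes the PMB ether (cation trapped by pentamethylbenzene) and drives enol lactonisation with loss of methanol to the isocoumarin.

Step 3
Reactants: 6 6-hydroxy-8-methoxy-3-methyl-1H-isochromen-1-one
Product: 8 6-hydroxy-8-methoxy-3-methyl-1-oxo-1H-isochromene-5-carbaldehyde, via 5-hydroxymethyl phenol 7 (not isolated)
Conditions: MgCl2 (2 equiv), Et3N (4 equiv), (CH2O)n (6 equiv), MeCN, reflux; 1 M HCl work-up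
Reagents that add atoms: formaldehyde (from paraformaldehyde) C=O
Why: Casnati–Skattebøl magnesium-mediated ortho-formylation, in which the magnesium phenoxide delivers formaldehyde to an ortho carbon and a second formaldehyde oxidises the hydroxymethyl intermediate by hydride transfer; C5 (ortho to OH, para to the C8 OMe, the naphthol-α-like position) should be preferred over C7 between the two oxygens, by analogy with 3-methoxyphenol and 2-naphthol.

Step 4
Reactants: 9 3-(hydroxymethyl)-5-methoxyphenol
Product: 10 {3-methoxy-5-[(triisopropylsilyl)oxy]phenyl}methanol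
Conditions: NaH (1.0 equiv), THF, 0 °C; TIPSCl (1.0 equiv), 0 °C → rt
Reagents that add atoms: chlorotriisopropylsilane CC(C)[Si](Cl)(C(C)C)C(C)C
Why: O-silylation of the sodium phenoxide, since one equivalent of NaH deprotonates only the phenol (far more acidic than the benzylic alcohol) and TIPSCl should therefore react at the aryl oxygen.

Step 5
Reactants: 10 {3-methoxy-5-[(triisopropylsilyl)oxy]phenyl}methanol
Product: 12 {2-bromo-3-methoxy-5-[(triisopropylsilyl)oxy]phenyl}methanol, via dilithio alkoxide 11 (not isolated)
Conditions: n-BuLi (2.3 equiv), TMEDA (2.3 equiv), Et2O–hexane, 0 °C → rt; BrCl2C–CCl2Br (1.2 equiv), −78 °C → rt; aq NH4Cl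
Reagents that add atoms: 1,2-dibromo-1,1,2,2-tetrachloroethane BrC(Cl)(Cl)C(Cl)(Cl)Br
Why: Directed ortho-metalation of the lithium benzyl alkoxide, in which CH2OLi and OMe cooperate to direct lithiation to the carbon between them while the bulky, non-coordinating OTIPS group shields its own ortho positions, followed by bromine transfer to the aryllithium.

Step 6
Reactants: 12 {2-bromo-3-methoxy-5-[(triisopropylsilyl)oxy]phenyl}methanol
Product: 13 [4-bromo-3-methoxy-5-(methoxymethyl)phenoxy]triisopropylsilane
Conditions: NaH (1.3 equiv), MeI (2 equiv), THF, 0 °C → rt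
Reagents that add atoms: iodomethane CI
Why: Williamson methylation of the primary alkoxide, to which the aryl bromide and the hindered aryl TIPS ether should be inert.

Step 7
Reactants: 13 [4-bromo-3-methoxy-5-(methoxymethyl)phenoxy]triisopropylsilane (1.3 equiv); 8 6-hydroxy-8-methoxy-3-methyl-1-oxo-1H-isochromene-5-carbaldehyde
Product: 16 6-hydroxy-8-methoxy-5-({2-methoxy-6-(methoxymethyl)-4-[(triisopropylsilyl)oxy]phenyl}methyl)-3-methyl-1H-isochromen-1-one, via aryllithium 14 (not isolated), via diaryl carbinol 15 (not isolated)
Conditions: 13, n-BuLi (1.05 equiv per 13), THF, −78 °C; add 8 pre-treated with LiHMDS (1.0 equiv), THF, −78 → −30 °C; then Et3SiH (3 equiv), TFA (excess), CH2Cl2 added to the same flask, −30 → 0 °C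
Reagents that add atoms: none
Why: Bromine–lithium exchange turns 13 into aryllithium 14, whose carbanionic carbon is the future C1 of the phenol ring and is held between the chelating OMe and CH2OMe groups; 14 adds to the formyl carbon of the lithium phenoxide of 8, forming the CH–aryl bond and giving carbinol 15. On acidification 15 ionises to a benzhydryl cation that is an O-protonated o-quinone methide, stabilised by the C6 hydroxyl (ortho) and C8 methoxy group (para) of the isocoumarin benzo ring and by the ortho-OMe and para-silyloxy groups of the other ring, and Et3SiH delivers hydride to it to leave the CH2 bridge. The closest known reaction types are the addition of aryllithiums to salicylaldehydes and the ionic (Kursanov–Parnes) hydrogenation of electron-rich benzhydrols. No ring is closed and no stereocentre survives, because the carbinol centre of racemic 15 is removed in the same pot. The step needs regioselectivity on the phenol ring and chemoselectivity for the aldehyde over the lactone: the first is fixed by the carbon–bromine bond of 13, so that coupling can occur only at the carbon between OMe and CH2OMe and para to the silyloxy group (a site that a Friedel–Crafts alkylation could not distinguish from the one para to OMe), and the second by the intrinsically higher electrophilicity of the aldehyde at −78 °C together with the C6 phenoxide, which is para-conjugated to the lactone carbonyl and deactivates it.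

Step 8
Reactants: 16 6-hydroxy-8-methoxy-5-({2-methoxy-6-(methoxymethyl)-4-[(triisopropylsilyl)oxy]phenyl}methyl)-3-methyl-1H-isochromen-1-one
Product: 17 6-hydroxy-5-{[4-hydroxy-2-methoxy-6-(methoxymethyl)phenyl]methyl}-8-methoxy-3-methyl-1H-isochromen-1-one (CNP0481202.0)
Conditions: TBAF (1.2 equiv), AcOH (1.5 equiv), THF, 0 °C
Reagents that add atoms: none
Why: Fluoride-mediated cleavage of the aryl silyl ether, buffered with AcOH so that the liberated phenoxide is protonated at once and the enol lactone is not exposed to base.

Compound list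
1 | methyl 2,4-dihydroxy-6-methylbenzoate (methyl orsellinate) | COC(=O)c1c(C)cc(O)cc1O | starting material
2 | methyl 2-hydroxy-4-[(4-methoxyphenyl)methoxy]-6-methylbenzoate | COC(=O)c1c(C)cc(OCc2ccc(OC)cc2)cc1O | intermediate
3 | methyl 2-methoxy-4-[(4-methoxyphenyl)methoxy]-6-methylbenzoate | COC(=O)c1c(C)cc(OCc2ccc(OC)cc2)cc1OC | intermediate
4 | methyl 2-methoxy-4-[(4-methoxyphenyl)methoxy]-6-(2-oxopropyl)benzoate | COC(=O)c1c(CC(C)=O)cc(OCc2ccc(OC)cc2)cc1OC | intermediate
5 | methyl 4-hydroxy-2-methoxy-6-(2-oxopropyl)benzoate | COC(=O)c1c(CC(C)=O)cc(O)cc1OC | intermediate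
6 | 6-hydroxy-8-methoxy-3-methyl-1H-isochromen-1-one | Cc1cc2cc(O)cc(OC)c2c(=O)o1 | intermediate
7 | 6-hydroxy-5-(hydroxymethyl)-8-methoxy-3-methyl-1H-isochromen-1-one | Cc1cc2c(CO)c(O)cc(OC)c2c(=O)o1 | intermediate
8 | 6-hydroxy-8-methoxy-3-methyl-1-oxo-1H-isochromene-5-carbaldehyde | Cc1cc2c(C=O)c(O)cc(OC)c2c(=O)o1 | intermediate
9 | 3-(hydroxymethyl)-5-methoxyphenol | COc1cc(O)cc(CO)c1 | starting material
10 | {3-methoxy-5-[(triisopropylsilyl)oxy]phenyl}methanol | COc1cc(CO)cc(O[Si](C(C)C)(C(C)C)C(C)C)c1 | intermediate
11 | lithium {2-lithio-3-methoxy-5-[(triisopropylsilyl)oxy]phenyl}methanolate | [Li]OCc1cc(O[Si](C(C)C)(C(C)C)C(C)C)cc(OC)c1[Li] | intermediate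
12 | {2-bromo-3-methoxy-5-[(triisopropylsilyl)oxy]phenyl}methanol | COc1cc(O[Si](C(C)C)(C(C)C)C(C)C)cc(CO)c1Br | intermediate
13 | [4-bromo-3-methoxy-5-(methoxymethyl)phenoxy]triisopropylsilane | COCc1cc(O[Si](C(C)C)(C(C)C)C(C)C)cc(OC)c1Br | intermediate
14 | {2-methoxy-6-(methoxymethyl)-4-[(triisopropylsilyl)oxy]phenyl}lithium | COCc1cc(O[Si](C(C)C)(C(C)C)C(C)C)cc(OC)c1[Li] | intermediate
15 | rac-6-hydroxy-5-(hydroxy{2-methoxy-6-(methoxymethyl)-4-[(triisopropylsilyl)oxy]phenyl}methyl)-8-methoxy-3-methyl-1H-isochromen-1-one | COCc1cc(O[Si](C(C)C)(C(C)C)C(C)C)cc(OC)c1C(O)c1c(O)cc(OC)c2c(=O)oc(C)cc12 | intermediate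
16 | 6-hydroxy-8-methoxy-5-({2-methoxy-6-(methoxymethyl)-4-[(triisopropylsilyl)oxy]phenyl}methyl)-3-methyl-1H-isochromen-1-one | COCc1cc(O[Si](C(C)C)(C(C)C)C(C)C)cc(OC)c1Cc1c(O)cc(OC)c2c(=O)oc(C)cc12 | intermediate
17 | 6-hydroxy-5-{[4-hydroxy-2-methoxy-6-(methoxymethyl)phenyl]methyl}-8-methoxy-3-methyl-1H-isochromen-1-one (CNP0481202.0) | COCc1cc(O)cc(OC)c1Cc1c(O)cc(OC)c2c(=O)oc(C)cc12 | target

Total step count: 8. Longest linear sequence: 5 steps (1 → 2 → 3 → 7 → 8; the branch 4 → 5 → 6 → 7 → 8 is equally long).

Steps most likely to fail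

Step 7. The addition may stall because the phenoxide lowers the electrophilicity of the formyl group, and proton transfer from the 3-methyl group or attack at the lactone carbonyl may compete. In the reduction stage the benzhydryl cation may be captured by the neighbouring CH2OMe oxygen with loss of the O-methyl group. The fallback sets out from 8 and comes back at 16, and replaces the acid stage by an anionic o-quinone-methide cascade. Compound 8 would be treated with Boc2O, DIPEA and cat. DMAP to give tert-butyl (5-formyl-8-methoxy-3-methyl-1-oxo-1H-isochromen-6-yl) carbonate F1, whose aldehyde is no longer deactivated by a phenoxide. The arylmagnesium bromide made from 14 with MgBr2·OEt2 would add at −78 °C, and the new alkoxide would take over the Boc group to give tert-butyl (6-hydroxy-8-methoxy-3-methyl-1-oxo-1H-isochromen-5-yl){2-methoxy-6-(methoxymethyl)-4-[(triisopropylsilyl)oxy]phenyl}methyl carbonate F2 as its magnesium phenoxide. On warming this would expel tert-butyl carbonate to give 8-methoxy-5-({2-methoxy-6-(methoxymethyl)-4-[(triisopropylsilyl)oxy]phenyl}methylidene)-3-methyl-1H-isochromene-1,6(5H)-dione F3, the aryl-substituted o-quinone methide. NaBH4 added to the flask would reduce F3 by conjugate hydride addition to 16.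

Step 3. Formylation of the ester-deactivated phenol may be slow, part of the attack may go to C7, and the hydroxymethyl intermediate may condense with a second molecule of 6 to a methylene-bridged dimer. The fallback sets out from 3 and comes back at 8, and marks C5 with bromine at the benzoate stage, where the 1,3-dialkoxy pattern directs the electrophile away from the carbon between the two oxygens. NBS in MeCN (0 °C → rt) should give methyl 3-bromo-6-methoxy-4-[(4-methoxyphenyl)methoxy]-2-methylbenzoate F4. The sequence of step 2 (LDA, N-methoxy-N-methylacetamide, then TFA/pentamethylbenzene and TsOH) would lead through methyl 3-bromo-6-methoxy-4-[(4-methoxyphenyl)methoxy]-2-(2-oxopropyl)benzoate F5 and methyl 3-bromo-4-hydroxy-6-methoxy-2-(2-oxopropyl)benzoate F6 to 5-bromo-6-hydroxy-8-methoxy-3-methyl-1H-isochromen-1-one F7. Palladium-catalysed reductive carbonylation of F7 (Pd(OAc)2, di(1-adamantyl)-n-butylphosphine, CO/H2, TMEDA, toluene, 100 °C) would then give 8.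

Step 5. Metalation may occur at another ring position or at the benzylic carbon, or the silyl group may migrate in the anion, so that isomeric bromides form. The fallback sets out from 9 and comes back at 12, and replaces directed metalation by electrophilic substitution. Para-selective bromination of the free phenol with Bu4NBr3 (1.0 equiv, CH2Cl2–MeOH, rt) should give 4-bromo-3-(hydroxymethyl)-5-methoxyphenol F8, the site para to OH being the one between OMe and CH2OH; any isomer brominated para to OMe would be removed by chromatography. Selective silylation of the phenoxide of F8 (NaH, TIPSCl, as in step 4) would give 12.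

Further compounds
F1 | step 7 | tert-butyl (5-formyl-8-methoxy-3-methyl-1-oxo-1H-isochromen-6-yl) carbonate | Cc1cc2c(C=O)c(OC(=O)OC(C)(C)C)cc(OC)c2c(=O)o1
F2 | step 7 | tert-butyl (6-hydroxy-8-methoxy-3-methyl-1-oxo-1H-isochromen-5-yl){2-methoxy-6-(methoxymethyl)-4-[(triisopropylsilyl)oxy]phenyl}methyl carbonate | COCc1cc(O[Si](C(C)C)(C(C)C)C(C)C)cc(OC)c1C(OC(=O)OC(C)(C)C)c1c(O)cc(OC)c2c(=O)oc(C)cc12
F3 | step 7 | 8-methoxy-5-({2-methoxy-6-(methoxymethyl)-4-[(triisopropylsilyl)oxy]phenyl}methylidene)-3-methyl-1H-isochromene-1,6(5H)-dione | COCc1cc(O[Si](C(C)C)(C(C)C)C(C)C)cc(OC)c1C=C1C(=O)C=C(OC)C2=C1C=C(C)OC2=O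
F4 | step 3 | methyl 3-bromo-6-methoxy-4-[(4-methoxyphenyl)methoxy]-2-methylbenzoate | COC(=O)c1c(C)c(Br)c(OCc2ccc(OC)cc2)cc1OC
F5 | step 3 | methyl 3-bromo-6-methoxy-4-[(4-methoxyphenyl)methoxy]-2-(2-oxopropyl)benzoate | COC(=O)c1c(CC(C)=O)c(Br)c(OCc2ccc(OC)cc2)cc1OC
F6 | step 3 | methyl 3-bromo-4-hydroxy-6-methoxy-2-(2-oxopropyl)benzoate | COC(=O)c1c(CC(C)=O)c(Br)c(O)cc1OC
F7 | step 3 | 5-bromo-6-hydroxy-8-methoxy-3-methyl-1H-isochromen-1-one | Cc1cc2c(Br)c(O)cc(OC)c2c(=O)o1
F8 | step 5 | 4-bromo-3-(hydroxymethyl)-5-methoxyphenol | COc1cc(O)cc(CO)c1Br
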